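## The problem

Vidalol B (13) is 2-bromo-4,6-bis[(2,3-dibromo-4,5-dihydroxyphenyl)methyl]benzene-1,3,5-triol: a hexasubstituted bromophloroglucinol (ring A) joined through two methylene bridges to two identical pentasubstituted dibromocatechols (rings B and C). The target has no stereocenter, so the task is one of regiochemistry and of handling an electron-rich compound with seven phenols and five bromines. In each outer ring the order of substituents is CH2–C, C–Br, C–Br, C–OH, C–OH, C–H, a pattern that direct bromination of a catechol does not give, because bromine enters para to oxygen and not between an oxygen and a second bromine. Ring A carries its bromine on a carbon flanked by two oxygens, a C–Br bond that acid and bromide together can shift, and the aryl–CH2 bonds of a para-hydroxybenzyl phloroglucinol can be reopened by strong acid. The free catechols and the phloroglucinol oxidise readily in air, most of all in base, so the phenols should stay masked until the last step and be released under acidic, non-oxidising conditions. The feature that opens the route is this: counted from the benzylic carbon, C4–OH, C5–OH, C3–Br and C2–Br of rings B and C are the four contiguous substituents obtained when 1,2-dibromobenzene (1) is oxygenated across the ring bond next to one bromine. The two C–H carbons that remain are the bridge position and the ring hydrogen.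

## Retrosynthesis

**13 to 12.** The seven phenols are masked as three methyl ethers on ring A and two methylene acetals on rings B and C, and all five ether functions are cut in one Lewis-acidic operation at the end. The methyl ethers arrive with the commercial ring A building block 10. The acetals are chosen because they also control regiochemistry earlier in the route. The forward step must cleave five ether functions without touching five aryl C–Br bonds or the two benzylic C–C bonds.

**12 to 9 and 10.** The two bonds between ring A and the bridge carbons are cut, not the bonds between the bridge carbons and rings B and C. Arene 10 has exactly two unsubstituted ring carbons, each flanked by two methoxy groups, so it is a strong nucleophile that cannot be alkylated a third time. The opposite polarity would make ring A the electrophile and 6 the nucleophile, pairing an over-stabilised benzylic cation with a ring deactivated by two bromines. The cut divides a C25 intermediate into one C9 arene and two copies of a C8 benzylic chloride. The forward reaction must alkylate twice, the second time at a hindered carbon, and leave the ring A bromine in place.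

**9 to 6 and 7.** The bond between the outer ring and its chloromethyl carbon is cut, with formaldehyde 7 as the one-carbon source. The cyclic acetal makes this cut reliable. It holds both oxygen lone pairs in conjugation with the ring, and benzodioxoles substitute para to oxygen. C6 of 6 is para to O3, the oxygen next to the bromine-bearing carbon, and is the position the target requires. Had the oxygens of 4 been masked as two separate methyl ethers, the one between bromine and the other methoxy group would be twisted out of conjugation, and substitution could drift to the other free carbon. The forward reaction must give mono-substitution para to oxygen on a deactivated ring.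

**6 to 4 and 5.** The two acetal C–O bonds are cut, giving catechol 4 and dibromomethane 5. This is a routine protection. The precursor is a six-carbon catechol with all four heteroatom substituents in place.

**4 to 3.** No skeletal bond is cut. The catechol is traced to its dihydro form, the cis-dihydrodiol 3, and the forward step is a dehydrogenation that removes both stereocenters. It must avoid acid, which dehydrates 3 to phenols and loses one oxygen.

**3 to 1 and 2.** Both C–O bonds of the future catechol are cut at once, leading to 1 and dioxygen 2. No neighbouring cut delivers oxygen, oxygen, bromine, bromine on four contiguous carbons from a commercial arene in one operation. Electrophilic routes to 4 need several steps and a directing group. The forward step must oxygenate the ring bond next to bromine and not the distal one, which the enzyme toluene dioxygenase does with halobenzenes.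

## Roads not taken

**Alternative 1:** Ring A would be cut at the two C–C bonds flanking one of its C–OH carbons, with that carbon supplied by carbon monoxide A2. The precursor is the acyclic 3-acetoxy-1,4-enyne A1, 1,7-bis(2,3-dibromo-4,5-dimethoxyphenyl)-3-methoxyhept-2-en-5-yn-4-yl acetate, which already carries both benzyl groups. In the forward key step the chloro-bridged dimer [Rh(CO)2Cl]2 A3, a complex of monovalent rhodium, would trigger a 1,2-acetoxy shift at the propargylic ester under an atmosphere of A2. Insertion of A2 between the alkyne and alkene termini would then close ring A as the resorcinol monoacetate A4.
- Merits: every substituent of ring A is placed by the connectivity of A1. No electrophilic substitution is run on a bromophloroglucinol ether, and the ring A bromine would be introduced last at the only remaining C–H.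
- Weak points: the route builds the one ring that can be bought complete. A1 needs a linear sequence of perhaps six to eight operations to join two benzyl fragments through a seven-carbon chain containing an enol ether and a propargylic ester, both sensitive. Four aryl bromides are exposed to A3 under heating. The real difficulty, the oxygen, oxygen, bromine, bromine array of rings B and C, is not addressed.
- Comparison: this road is better in the positional security of ring A and in keeping its bromine away from acid. The chosen plan sets against this six steps in all from commercial 1 and 10, an acid by-product in the bond-forming step that contains no bromide, and a key step that solves the outer-ring pattern itself.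

**Alternative 2:** Each outer ring would be cut at the two ring C–C bonds that join a four-carbon furan unit to a two-carbon alkyne unit. The precursor A5, 2-bromo-4,6-bis[(3,4-dibromofuran-2-yl)methyl]-1,3,5-trimethoxybenzene, would undergo two Diels–Alder additions with methyl 3-bromopropiolate A6 to give the bis(7-oxanorbornadiene) A7.
- Merits: both outer rings are formed in one operation. Their substituents are fixed by the connectivity of the cycloaddition, so there is no question of electrophilic regiochemistry on rings B and C. The bridging oxygen becomes one of the catechol oxygens. The chemistry runs in ordinary glassware and does not depend on fermentation productivity.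
- Weak points: the 3,4-dibromofuran units of A5 are electron-poor, sluggish dienes even toward an activated alkyne such as A6, and their adducts tend to revert. The ester must end up next to the substituted bridgehead twice. After the cycloaddition each ring still needs an aromatising opening of the oxygen bridge in the right sense, removal of the ester carbon, and exchange of the bromine next to it for oxygen. That is at least four further operations in the presence of many other C–Br bonds. The four stereocenters of A7 are irrelevant to 13 but give mixtures along the way.
- Comparison: this road is at least as good in regiochemical certainty on the outer rings and better in scalability of equipment. The chosen plan obtains the same four contiguous substituents in one enzymatic step from 1 and is shorter by several steps.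

**Alternative 3:** The three C–O bonds of ring A would be cut. In the precursor A8, (5-bromo-2,4,6-trifluoro-1,3-phenylene)bis[(2,3-dibromo-4,5-dimethoxyphenyl)methanone], each fluoride is ortho or para to both aroyl carbonyls. Threefold nucleophilic aromatic substitution by sodium methoxide A9 would give the bis-ketone A10.
- Merits: the substitution with A9 is robust and its regiochemistry is fixed by the positions of the fluorides. The carbonyl linkers exclude over-alkylation, and no Friedel–Crafts reaction is run on an electron-rich bromoarene.
- Weak points: it makes C–O bonds that 10 already contains. A8 must be assembled by two successive aryl-metal acylations on a ring bearing fluorine and bromine, where aryne formation threatens. The aroyl partner, with its oxygen, oxygen, bromine, bromine pattern, must be made separately. Two hindered diaryl ketones in A10 then have to be reduced to methylene groups without loss of C–Br bonds, and seven methyl ethers must be cleaved at the end.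
- Comparison: this road is more secure in regiochemistry at each bond and needs no biotransformation. The chosen plan is shorter by roughly three or four steps, and its key step builds the outer-ring pattern that Alternative 3 must obtain separately.

Key step: step 1

Assumption (remark on the chemistry): glucose-fed whole cells supply the NADH consumed in step 1 and re-oxidise the NADH formed in step 2 by respiration; the (1S,2S) configuration written for 3 is the sense toluene dioxygenase shows with halobenzenes and is erased in step 2, so nothing downstream depends on it.

## Route

Step 1
Reactants: 1 1,2-dibromobenzene; 2 dioxygen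
Product: 3 (1S,2S)-3,4-dibromocyclohexa-3,5-diene-1,2-diol (cis-diol)
Conditions: whole cells of E. coli JM109(pDTG601) expressing toluene dioxygenase, glucose, air, pH 7 medium, 35 °C; EtOAc extraction at pH 7–8, crystallisation
Reagents that add atoms: none
Why: Toluene dioxygenase is a Rieske non-heme iron dioxygenase: two electrons from NADH reach the mononuclear iron site through the reductase and ferredoxin components, dioxygen is activated there, and both of its oxygen atoms are transferred to adjacent ring carbons of the bound arene. The closest known reaction type is the whole-cell cis-dihydroxylation of mono- and dihalobenzenes by this enzyme, a substrate class to which 1 belongs. The two C–O bonds form at C3 and C4 of 1 (C2 and C1 of 3), no ring is closed, and the arene is dearomatised to a 1,3-diene. Both new stereocenters are set by the enzyme: the cis relationship follows from delivery of both oxygens of one iron-bound dioxygen to the same face, and the absolute sense (1S,2S) is fixed by the orientation of the arene in the active site, as for other halobenzenes. The selectivity needed is oxygenation of the ring bond next to a bromine and not of the distal C4–C5 bond, and the enzyme's preference for the bond ortho and meta to a halogen supplies it. Because 1 has a twofold axis, the two bonds that flank the bromines are equivalent, so this mode can give only one constitutional isomer. The diol is kept cold and neutral to slightly basic during isolation, since acid dehydrates it to a phenol.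

Step 2
Reactants: 3 (1S,2S)-3,4-dibromocyclohexa-3,5-diene-1,2-diol
Product: 4 3,4-dibromobenzene-1,2-diol (3,4-dibromocatechol)
Conditions: whole cells of recombinant E. coli expressing toluene cis-dihydrodiol dehydrogenase (TodD, e.g. strain JM109(pDTG602)), pH 7 phosphate buffer, air, 30 °C; acidify to pH 3, EtOAc, under N2
Reagents that add atoms: none
Why: Enzymatic dehydrogenation: the NAD+-dependent cis-dihydrodiol dehydrogenase oxidises one carbinol and the resulting ketone enolises to the aromatic catechol, the natural next reaction of the toluene pathway and one that accepts halogenated diols. The neutral medium avoids acid-catalysed dehydration of 3 to a phenol, and both stereocenters are erased.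

Step 3
Reactants: 4 3,4-dibromobenzene-1,2-diol; 5 dibromomethane
Product: 6 4,5-dibromo-1,3-benzodioxole
Conditions: CH2Br2 (1.5 equiv), Cs2CO3 (2.5 equiv), DMF, 100 °C, N2
Reagents that add atoms: none
Why: Double Williamson etherification: two phenoxide displacements on CH2Br2, the second intramolecular and closing the five-membered acetal, a standard methylenation of catechols that is run under N2 to protect the catechol from air.

Step 4
Reactants: 6 4,5-dibromo-1,3-benzodioxole; 7 formaldehyde (used as paraformaldehyde)
Product: 9 4,5-dibromo-6-(chloromethyl)-1,3-benzodioxole, via (6,7-dibromo-1,3-benzodioxol-5-yl)methanol 8 (not isolated)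
Conditions: (CH2O)n, HCl (gas), ZnCl2 (cat.), AcOH, 60 °C
Reagents that add atoms: hydrogen chloride, Cl
Why: Blanc chloromethylation, an electrophilic aromatic substitution by protonated formaldehyde followed by conversion of the benzylic alcohol 8 into the chloride by HCl; benzodioxoles substitute para to oxygen, and C6 is para to O3 while C7 is only ortho to O1, so the chloromethyl group should enter next to C5–Br as the target requires. The two bromines deactivate the ring enough that the product should not alkylate a second molecule of 6 at this temperature.

Step 5
Reactants: 9 4,5-dibromo-6-(chloromethyl)-1,3-benzodioxole (2.2 equiv); 10 2-bromo-1,3,5-trimethoxybenzene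
Product: 12 2-bromo-4,6-bis[(6,7-dibromo-1,3-benzodioxol-5-yl)methyl]-1,3,5-trimethoxybenzene, via 2-bromo-4-[(6,7-dibromo-1,3-benzodioxol-5-yl)methyl]-1,3,5-trimethoxybenzene 11 (not isolated)
Conditions: FeCl3 (10 mol %), CH2Cl2, 0 °C to rt
Reagents that add atoms: none
Why: Friedel–Crafts benzylation: FeCl3 ionises the benzylic chloride to a cation stabilised by the para oxygen, and 10 captures it at its two free ring carbons, each flanked by two methoxy groups, first to 11 and then to 12; a third alkylation is impossible. The only by-product is HCl, so no bromide is present to shuttle the ring A bromine, and the deactivated ring of 9 does not compete as a nucleophile.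

Step 6
Reactants: 12 2-bromo-4,6-bis[(6,7-dibromo-1,3-benzodioxol-5-yl)methyl]-1,3,5-trimethoxybenzene
Product: 13 vidalol B, 2-bromo-4,6-bis[(2,3-dibromo-4,5-dihydroxyphenyl)methyl]benzene-1,3,5-triol
Conditions: BBr3 (12 equiv), CH2Cl2, −78 °C to rt; then H2O, 0 °C; EtOAc extraction under N2
Reagents that add atoms: none
Why: Lewis-acid ether cleavage: BBr3 coordinates each ether oxygen and bromide attacks the methyl or acetal carbon, giving bromomethane, aryl bromomethyl ethers and aryl borates that water hydrolyses to the seven phenols with release of formaldehyde. Aryl C–Br bonds are inert to BBr3, and the acidic, non-oxidising medium suits the air-sensitive polyphenol.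

## Compound list

1 | 1,2-dibromobenzene | Brc1ccccc1Br | starting material
2 | dioxygen | O=O | starting material
3 | (1S,2S)-3,4-dibromocyclohexa-3,5-diene-1,2-diol | O[C@@H]1[C@H](O)C(Br)=C(Br)C=C1 | intermediate
4 | 3,4-dibromobenzene-1,2-diol | Oc1ccc(Br)c(Br)c1O | intermediate
5 | dibromomethane | BrCBr | starting material
6 | 4,5-dibromo-1,3-benzodioxole | Brc1ccc2OCOc2c1Br | intermediate
7 | formaldehyde (used as paraformaldehyde) | C=O | starting material
8 | (6,7-dibromo-1,3-benzodioxol-5-yl)methanol | OCc1cc2OCOc2c(Br)c1Br | intermediate
9 | 4,5-dibromo-6-(chloromethyl)-1,3-benzodioxole | ClCc1cc2OCOc2c(Br)c1Br | intermediate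
10 | 2-bromo-1,3,5-trimethoxybenzene | COc1cc(OC)c(Br)c(OC)c1 | starting material
11 | 2-bromo-4-[(6,7-dibromo-1,3-benzodioxol-5-yl)methyl]-1,3,5-trimethoxybenzene | COc1cc(OC)c(Br)c(OC)c1Cc1cc2OCOc2c(Br)c1Br | intermediate
12 | 2-bromo-4,6-bis[(6,7-dibromo-1,3-benzodioxol-5-yl)methyl]-1,3,5-trimethoxybenzene | COc1c(Br)c(OC)c(Cc2cc3OCOc3c(Br)c2Br)c(OC)c1Cc1cc2OCOc2c(Br)c1Br | intermediate
13 | vidalol B, 2-bromo-4,6-bis[(2,3-dibromo-4,5-dihydroxyphenyl)methyl]benzene-1,3,5-triol | Oc1cc(Cc2c(O)c(Br)c(O)c(Cc3cc(O)c(O)c(Br)c3Br)c2O)c(Br)c(Br)c1O | target

## Step count and risks

Total: 6 steps. Longest linear sequence: 6 steps (1 to 3 to 4 to 6 to 9 to 12 to 13); arene 10 is bought.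

**Step 1 (key step).** The dense, poorly soluble dihalide may be turned over slowly and may poison the cells, giving low volumetric productivity. Some oxygenation may occur at the distal ring bond, and the diol may dehydrate to phenols during isolation.

Fallback: leave the enzymatic step and reach 4 from 1 by arene chemistry. Deprotonation of 1 next to bromine (lithium diisopropylamide, THF, −78 °C) with B(OiPr)3 present as an in situ trap, followed by hydrolysis, would give (2,3-dibromophenyl)boronic acid F1. Oxidation with H2O2 and NaOH would give 2,3-dibromophenol F2. Ortho-formylation (MgCl2, Et3N, paraformaldehyde, MeCN, reflux) would give 3,4-dibromo-2-hydroxybenzaldehyde F3. Dakin oxidation (H2O2, NaOH) would convert the formyl group into the second hydroxyl. The fallback sets out from 1 and returns to the route at 4.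

**Step 2.** The dehydrogenase may accept the dibromo diol poorly. The catechol may inhibit the cells and may be oxidised further and polymerise in the aerated medium.

Fallback: chemical oxidation of one allylic carbinol of 3 with activated dimethyl sulfoxide (SO3·pyridine, DMSO, Et3N, 0 °C, Parikh–Doering oxidation), followed by spontaneous enolisation to the aromatic ring. A Na2S2O4 wash would return any over-oxidised material to the catechol. It sets out from 3 and returns at 4; no new compound is isolated on the way, so its entry below is F0.

**Step 4.** Substitution on the deactivated ring may stall. The product chloride may alkylate unreacted 6 to a diarylmethane, some attack may occur ortho to oxygen at C7, and forcing acid may open the acetal.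

Fallback: replace alkylation by acylation-type chemistry, whose product is deactivated towards a second substitution. Rieche formylation of 6 (Cl2CHOMe, TiCl4, CH2Cl2, 0 °C) would give 6,7-dibromo-1,3-benzodioxole-5-carbaldehyde F4, which can be purified by crystallisation. NaBH4 in MeOH would reduce it to 8, and SOCl2 in CH2Cl2 would give the chloride. It sets out from 6 and returns at 9.

**Step 5.** The second benzylation at the hindered carbon may remain incomplete. Acid may promote migration or loss of the ring A bromine and transfer of benzyl groups between rings.

Fallback: form the C–C bonds before ring A carries bromine. Chloride 9 (2.0 equiv) would be combined with commercial 1,3,5-trimethoxybenzene F5 under the same FeCl3 catalysis. Reaction would pass through 2-[(6,7-dibromo-1,3-benzodioxol-5-yl)methyl]-1,3,5-trimethoxybenzene F6 to 2,4-bis[(6,7-dibromo-1,3-benzodioxol-5-yl)methyl]-1,3,5-trimethoxybenzene F7. The stoichiometry and the falling reactivity after each alkylation limit a third benzylation. N-Bromosuccinimide (MeCN, 0 °C) would then brominate the one remaining ring A carbon, far more nucleophilic than the outer rings. It sets out from 9 and returns at 12.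

**Step 6.** Cleavage of five ether functions in one molecule may stop short. The halomethyl fragments released from the acetals may re-alkylate the free outer-ring carbons, strong acid may reopen the benzylic C–C bonds, and air may oxidise the product during work-up.

Fallback: unmask in two stages by different mechanisms. BCl3 (CH2Cl2, 0 °C, then MeOH) opens methylene acetals in preference to methyl ethers and would give 5,5'-[(5-bromo-2,4,6-trimethoxy-1,3-phenylene)bis(methylene)]bis(3,4-dibromobenzene-1,2-diol) F8, from which the one-carbon fragments are washed away. The three hindered methyl ethers would then be removed by soft-nucleophile demethylation (AlCl3, EtSH, CH2Cl2, 0 °C). It sets out from 12 and returns at 13.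

## Further compounds

F1 | step 1 | (2,3-dibromophenyl)boronic acid | OB(O)c1cccc(Br)c1Br
F2 | step 1 | 2,3-dibromophenol | Oc1cccc(Br)c1Br
F3 | step 1 | 3,4-dibromo-2-hydroxybenzaldehyde | O=Cc1ccc(Br)c(Br)c1O
F0 | step 2 | none | none
F4 | step 4 | 6,7-dibromo-1,3-benzodioxole-5-carbaldehyde | O=Cc1cc2OCOc2c(Br)c1Br
F5 | step 5 | 1,3,5-trimethoxybenzene | COc1cc(OC)cc(OC)c1
F6 | step 5 | 2-[(6,7-dibromo-1,3-benzodioxol-5-yl)methyl]-1,3,5-trimethoxybenzene | COc1cc(OC)c(Cc2cc3OCOc3c(Br)c2Br)c(OC)c1
F7 | step 5 | 2,4-bis[(6,7-dibromo-1,3-benzodioxol-5-yl)methyl]-1,3,5-trimethoxybenzene | COc1cc(OC)c(Cc2cc3OCOc3c(Br)c2Br)c(OC)c1Cc1cc2OCOc2c(Br)c1Br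
F8 | step 6 | 5,5'-[(5-bromo-2,4,6-trimethoxy-1,3-phenylene)bis(methylene)]bis(3,4-dibromobenzene-1,2-diol) | COc1c(Br)c(OC)c(Cc2cc(O)c(O)c(Br)c2Br)c(OC)c1Cc1cc(O)c(O)c(Br)c1Br
A1 | alternative 1 | 1,7-bis(2,3-dibromo-4,5-dimethoxyphenyl)-3-methoxyhept-2-en-5-yn-4-yl acetate (racemic, alkene geometry immaterial) | CC(=O)OC(C#CCc1cc(OC)c(OC)c(Br)c1Br)C(OC)=CCc1cc(OC)c(OC)c(Br)c1Br
A2 | alternative 1 | carbon monoxide | [C-]#[O+]
A3 | alternative 1 | [Rh(CO)2Cl]2, tetracarbonyldi-μ-chlorodirhodium | [C-]#[O+].[C-]#[O+].[C-]#[O+].[C-]#[O+].[Cl-].[Cl-].[Rh+].[Rh+]
A4 | alternative 1 | 3-hydroxy-5-methoxy-2,4-bis[(2,3-dibromo-4,5-dimethoxyphenyl)methyl]phenyl acetate | CC(=O)Oc1cc(OC)c(Cc2cc(OC)c(OC)c(Br)c2Br)c(O)c1Cc1cc(OC)c(OC)c(Br)c1Br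
A5 | alternative 2 | 2-bromo-4,6-bis[(3,4-dibromofuran-2-yl)methyl]-1,3,5-trimethoxybenzene | COc1c(Br)c(OC)c(Cc2occ(Br)c2Br)c(OC)c1Cc1occ(Br)c1Br
A6 | alternative 2 | methyl 3-bromopropiolate | COC(=O)C#CBr
A7 | alternative 2 | dimethyl 1,1'-[(5-bromo-2,4,6-trimethoxy-1,3-phenylene)bis(methylene)]bis(3,5,6-tribromo-7-oxabicyclo[2.2.1]hepta-2,5-diene-2-carboxylate), one diastereomer | COc1c(Br)c(OC)c(C[C@@]23O[C@@H](C(Br)=C2Br)C(Br)=C3C(=O)OC)c(OC)c1C[C@@]12O[C@@H](C(Br)=C1Br)C(Br)=C2C(=O)OC
A8 | alternative 3 | (5-bromo-2,4,6-trifluoro-1,3-phenylene)bis[(2,3-dibromo-4,5-dimethoxyphenyl)methanone] | O=C(c1cc(OC)c(OC)c(Br)c1Br)c1c(F)c(Br)c(F)c(C(=O)c2cc(OC)c(OC)c(Br)c2Br)c1F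
A9 | alternative 3 | sodium methoxide | [Na+].[O-]C
A10 | alternative 3 | (5-bromo-2,4,6-trimethoxy-1,3-phenylene)bis[(2,3-dibromo-4,5-dimethoxyphenyl)methanone] | O=C(c1cc(OC)c(OC)c(Br)c1Br)c1c(OC)c(Br)c(OC)c(C(=O)c2cc(OC)c(OC)c(Br)c2Br)c1OC
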